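**Retrosynthetic overview**
1. Numbering: ring A = benzo ring (C4a, C5–C8, C8a; a 2-methylresorcinol), ring B = quinone ring (C1–C4; C2 bears N, C3 bears CH3), ring C = 23-membered ansa ring; chain carbons C1' (amide C=O) to C17' (aryl ketone).
2. Ring C: C3'–C4' by an intramolecular Stille coupling (last C–C bond), N–C1' by acylation of a 2-aminoquinone obtained from a 2-methoxyquinone and NH3.
3. Ring B: C1–C8a by 6π electrocyclization of an aryl dienylketene released from a squarate-derived 4-aryl-4-silyloxycyclobutenone (aryllithium + dimethyl squarate, then MeLi). Enabling feature: in ring A, C5 already carries the C17' acyl group, so C8a–H is the only free ortho carbon of the aryl group, and C1 sits next to the heteroatom-bearing C2, which is the ketene carbon/alkoxy carbon pair of a squarate.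
4. C16'–C17' by CrCl2/NiCl2 coupling of the ring A aldehyde with the (Z)-alkenyl iodide of the C4'–C16' chain, before ring B exists. Chain: two Evans aldols (C12'/C13', C10'/C11'), chelate-controlled alkynylation (C14'), crotylboration (C8'/C9'), allenylzinc propargylation (C6'/C7'), hydroalumination–iodination (C15'=C16').
5. Order of rings: ring A (bought) → ring B (step 33) → ring C (step 37).

Key step: step 33

Assumptions: 23, 35 and 54 are taken as catalogue compounds; the carbinol carbon of the cyclobutene unit (10–13, 46–49) is carried as a mixture of both configurations because it becomes C4 of ring B in step 33.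

**Part A – ring A and the cyclobutenone**

Step 1
Reactants: 1 2-methylresorcinol
Product: 2 1,3-bis(methoxymethoxy)-2-methylbenzene
Conditions: MOMCl, i-Pr2NEt, CH2Cl2, 0 °C → rt
Reagents that add atoms: chloromethyl methyl ether, COCCl
Why: O-alkylation of both phenols (MOM ether formation) should give acetal ethers that survive the organolithium steps and direct the later ortho-lithiation.

Step 2
Reactants: 2 1,3-bis(methoxymethoxy)-2-methylbenzene
Product: 4 5-iodo-1,3-bis(methoxymethoxy)-2-methylbenzene, via aryl pinacol boronate 3 (not isolated)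
Conditions: [Ir(cod)OMe]2 (cat.), 4,4'-di-tert-butyl-2,2'-bipyridine, B2pin2, THF, 80 °C; then CuI (cat.), 1,10-phenanthroline, KI, MeOH/H2O, air, 80 °C
Reagents that add atoms: potassium iodide, [K+].[I-]
Why: Sterically controlled Ir-catalysed C–H borylation should take the only ring C–H without an ortho substituent (the future C4a), and copper-mediated iododeboronation then converts boronate 3 into the iodide.

Step 3
Reactants: 4 5-iodo-1,3-bis(methoxymethoxy)-2-methylbenzene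
Product: 6 6-iodo-2,4-bis(methoxymethoxy)-3-methylbenzaldehyde, via aryllithium 5 (not isolated)
Conditions: LiN(i-Pr)2, THF, −78 °C; then DMF; aq. NH4Cl
Reagents that add atoms: N,N-dimethylformamide, CN(C)C=O
Why: Directed ortho-lithiation at the C–H flanked by iodine and OMOM (the two remaining ring hydrogens are equivalent) followed by formylation should install the future C17'.

Step 4
Reactants: 6 6-iodo-2,4-bis(methoxymethoxy)-3-methylbenzaldehyde
Product: 7 1-(dimethoxymethyl)-6-iodo-2,4-bis(methoxymethoxy)-3-methylbenzene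
Conditions: HC(OMe)3, MeOH, PPTS (cat.), rt
Reagents that add atoms: trimethyl orthoformate, COC(OC)OC
Why: Acid-catalysed acetalization masks the aldehyde against the two organolithium reagents that follow.

Step 5
Reactants: 7 1-(dimethoxymethyl)-6-iodo-2,4-bis(methoxymethoxy)-3-methylbenzene; 8 dimethyl squarate
Product: 11 4-aryl-2,3-dimethoxy-4-(triethylsilyloxy)cyclobut-2-en-1-one (aryl = 2-(dimethoxymethyl)-3,5-bis(methoxymethoxy)-4-methylphenyl), via aryllithium 9 (not isolated), via lithium alkoxide 10 (not isolated)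
Conditions: n-BuLi, THF, −78 °C; then 8, −78 °C; then TESOTf, −78 → 0 °C
Reagents that add atoms: triethylsilyl trifluoromethanesulfonate, CC[Si](CC)(CC)OS(=O)(=O)C(F)(F)F
Why: Iodine–lithium exchange gives aryllithium 9, which adds 1,2 to one carbonyl of the squarate, and the tertiary alkoxide 10 is silylated in the same flask (first stage of the Moore quinone synthesis).

Step 6
Reactants: 11 4-aryl-2,3-dimethoxy-4-(triethylsilyloxy)cyclobut-2-en-1-one
Product: 13 4-[2-formyl-3,5-bis(methoxymethoxy)-4-methylphenyl]-2-methoxy-3-methyl-4-(triethylsilyloxy)cyclobut-2-en-1-one, via lithium methylcarbinolate 12 (not isolated)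
Conditions: MeLi, THF, −78 °C; then 1 M HCl, THF, 0 °C
Reagents that add atoms: methyllithium, [Li]C; water, O
Why: 1,2-Addition of MeLi to the vinylogous ester carbonyl and acid-induced allylic 1,3-transposition (Stork–Danheiser type, water entering at the methoxy-bearing terminus) should place CH3 at C3 and leave OCH3 next to the new carbonyl, while the same acid unmasks the aldehyde.

**Part B – chain C4'–C16'**

Step 7
Reactants: 14 (R)-4-benzyl-3-propionyloxazolidin-2-one; 15 methacrolein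
Product: 17 (R)-4-benzyl-3-[(2R,3R)-3-hydroxy-2,4-dimethylpent-4-enoyl]oxazolidin-2-one, via boron enolate 16 (not isolated)
Conditions: Bu2BOTf, Et3N, CH2Cl2, −78 → 0 °C; then 15, −78 → 0 °C; H2O2, pH 7 buffer, MeOH
Reagents that add atoms: none
Why: Evans syn aldol of the (Z)-boron enolate 16 through a Zimmerman–Traxler chair; the (R)-benzyl auxiliary sets C12' and C13'.

Step 8
Reactants: 17 aldol adduct
Product: 18 (R)-4-benzyl-3-[(2R,3R)-3-hydroxy-2-methyl-4-oxopentanoyl]oxazolidin-2-one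
Conditions: OsO4 (cat.), NaIO4, 2,6-lutidine, dioxane/H2O, rt
Reagents that add atoms: sodium periodate, [Na+].[O-]I(=O)(=O)=O
Why: Lemieux–Johnson cleavage of the 1,1-disubstituted alkene should give the methyl ketone that becomes C14'.

Step 9
Reactants: 18 hydroxy ketone
Product: 19 (R)-4-benzyl-3-[(2R,3R,4R)-3,4-dihydroxy-2,4-dimethylhept-5-ynoyl]oxazolidin-2-one
Conditions: CH3C≡CMgBr (3 equiv), THF, −78 → −40 °C; aq. NH4Cl
Reagents that add atoms: 1-propynylmagnesium bromide, CC#C[Mg]Br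
Why: Cram-chelate addition: the magnesium alkoxide at C13' and the ketone oxygen form a five-membered chelate that the alkynyl Grignard attacks opposite to C12', which sets C14' (13',14'-syn diol).

Step 10
Reactants: 19 diol
Product: 20 acetonide of 19 (2,2-dimethyl-1,3-dioxolane across O13'/O14')
Conditions: Me2C(OMe)2, PPTS (cat.), CH2Cl2, rt
Reagents that add atoms: 2,2-dimethoxypropane, COC(C)(C)OC
Why: Acetonide formation protects both hydroxyls, so the C11' aldehyde cannot close to a lactol with O14'.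

Step 11
Reactants: 20 acetonide imide
Product: 21 (S)-2-[(4R,5R)-2,2,5-trimethyl-5-(prop-1-ynyl)-1,3-dioxolan-4-yl]propan-1-ol
Conditions: LiBH4, MeOH (1 equiv), THF, 0 °C
Reagents that add atoms: none
Why: Reductive cleavage of the N-acyloxazolidinone by borohydride gives the primary alcohol without touching C12'.

Step 12
Reactants: 21 primary alcohol
Product: 22 C11' aldehyde (C11'–C16'; acetonide; alkyne)
Conditions: Dess–Martin periodinane, NaHCO3, CH2Cl2, 0 °C → rt
Reagents that add atoms: none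
Why: Dess–Martin oxidation under buffered non-basic conditions should give the α-methyl aldehyde without epimerization.

Step 13
Reactants: 23 3-[(4-methoxybenzyl)oxy]propanoic acid; 24 (S)-4-benzyloxazolidin-2-one
Product: 26 (S)-4-benzyl-3-{3-[(4-methoxybenzyl)oxy]propanoyl}oxazolidin-2-one, via mixed pivalic anhydride 25 (not isolated)
Conditions: PivCl, Et3N, THF, −20 °C; then 24, LiCl, rt
Reagents that add atoms: none
Why: N-acylation of the oxazolidinone through the mixed anhydride 25.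

Step 14
Reactants: 26 imide; 22 C11' aldehyde
Product: 28 syn aldol adduct (C9' imide carbonyl; C10' CH2OPMB; C11' OH), via boron enolate 27 (not isolated)
Conditions: Bu2BOTf, i-Pr2NEt, CH2Cl2, −78 → 0 °C; then 22, −78 → 0 °C; H2O2, pH 7 buffer, MeOH
Reagents that add atoms: none
Why: Evans syn aldol in which the (S)-benzyl auxiliary sets C10' and C11' (10',11'-syn, 11',12'-anti) under enolate control; the covalent boron enolate 27 should not expel the β-PMB-oxy group at −78 °C.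

Step 15
Reactants: 28 aldol adduct
Product: 29 C11' TBS ether of 28
Conditions: TBSOTf, 2,6-lutidine, CH2Cl2, −78 °C
Reagents that add atoms: tert-butyldimethylsilyl trifluoromethanesulfonate, CC(C)(C)[Si](C)(C)OS(=O)(=O)C(F)(F)F
Why: Silylation of the secondary alcohol blocks retro-aldol cleavage in the reduction that follows.

Step 16
Reactants: 29 silyl ether imide
Product: 30 C9' primary alcohol
Conditions: LiBH4, MeOH (1 equiv), THF, 0 °C
Reagents that add atoms: none
Why: Reductive removal of the auxiliary as in step 11.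

Step 17
Reactants: 30 primary alcohol
Product: 31 C9' aldehyde
Conditions: Dess–Martin periodinane, NaHCO3, CH2Cl2, 0 °C → rt
Reagents that add atoms: none
Why: Dess–Martin oxidation, mild enough to keep C10'.

Step 18
Reactants: 31 C9' aldehyde
Product: 32 homoallylic alcohol (C9' OH, C8' CH3, terminal vinyl = C7')
Conditions: (E)-but-2-ene, n-BuLi, KOt-Bu, THF, −45 °C; (+)-Ipc2BOMe, −78 °C; BF3·OEt2; then 31, −78 °C; NaOH, H2O2
Reagents that add atoms: (E)-crotylbis[(1S,2S,3S,5R)-isopinocampheyl]borane, C/C=C/CB([C@H]1C[C@H]2C[C@@H]([C@@H]1C)C2(C)C)[C@H]1C[C@H]2C[C@@H]([C@@H]1C)C2(C)C, made in the flask from (E)-but-2-ene, C/C=C/C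
Why: Brown crotylboration through a chair transition state: the (E)-crotyl group gives the 8',9'-anti relation and the isopinocampheyl groups of the (−)-α-pinene series direct the reagent to the Re face of the aldehyde, which sets C9' and C8' under reagent control.

Step 19
Reactants: 32 homoallylic alcohol
Product: 33 C9' TBS ether
Conditions: TBSOTf, 2,6-lutidine, CH2Cl2, −78 °C
Reagents that add atoms: tert-butyldimethylsilyl trifluoromethanesulfonate, CC(C)(C)[Si](C)(C)OS(=O)(=O)C(F)(F)F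
Why: Standard silylation of the secondary alcohol.

Step 20
Reactants: 33 terminal alkene
Product: 34 C7' aldehyde
Conditions: OsO4 (cat.), NaIO4, 2,6-lutidine, dioxane/H2O, rt
Reagents that add atoms: sodium periodate, [Na+].[O-]I(=O)(=O)=O
Why: Lemieux–Johnson cleavage of the monosubstituted alkene; the internal alkyne and the PMB ether should not react.

Step 21
Reactants: 35 (S)-4-(trimethylsilyl)but-3-yn-2-ol
Product: 36 (S)-4-(trimethylsilyl)but-3-yn-2-yl methanesulfonate
Conditions: MsCl, Et3N, CH2Cl2, −78 °C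
Reagents that add atoms: methanesulfonyl chloride, CS(=O)(=O)Cl
Why: O-sulfonylation does not touch the stereocenter.

Step 22
Reactants: 34 C7' aldehyde; 36 propargylic mesylate
Product: 38 homopropargylic alcohol (C7' OH, C6' CH3, C5'≡C4'–SiMe3), via allenylzinc 37 (not isolated)
Conditions: Pd(OAc)2 (5 mol%), PPh3 (5 mol%), Et2Zn, THF, −78 → −20 °C
Reagents that add atoms: none
Why: Marshall propargylation: zerovalent palladium displaces the mesylate in an anti SN2' sense, transmetalation gives allenylzinc 37, and its cyclic SE2' addition to the aldehyde gives the anti 6',7' relation, with C6' fixed by the mesylate configuration and C7' by the reagent rather than by C8'.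

Step 23
Reactants: 38 acetonide
Product: 39 7',13',14'-triol
Conditions: PPTS, MeOH, rt
Reagents that add atoms: none
Why: Acid-catalysed transacetalization should remove the acetonide while the two secondary TBS ethers and the alkynylsilane stay.

Step 24
Reactants: 39 triol
Product: 41 (Z)-16'-iodo-15'-ene triol, via cyclic alkenylalanate 40 (not isolated)
Conditions: NaAlH2(OCH2CH2OMe)2, THF, 0 °C → rt; then I2, −78 °C
Reagents that add atoms: iodine, [I][I]
Why: Alkoxide-directed trans-hydroalumination of the propargylic alcohol puts aluminium on the distal carbon C16' in the five-membered ring of 40, and iodinolysis with retention should give the alkenyl iodide with iodine cis to C14'.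

Step 25
Reactants: 41 triol
Product: 42 7',13',14'-tris(triethylsilyl) ether
Conditions: TESOTf, 2,6-lutidine, CH2Cl2, −78 → 0 °C
Reagents that add atoms: triethylsilyl trifluoromethanesulfonate, CC[Si](CC)(CC)OS(=O)(=O)C(F)(F)F
Why: The silyl triflate silylates the two secondary and the tertiary alcohol in one operation.

Step 26
Reactants: 42 PMB ether
Product: 43 primary alcohol at the C10' branch
Conditions: DDQ, CH2Cl2/pH 7 buffer, 0 °C
Reagents that add atoms: none
Why: Oxidative cleavage of the only PMB ether; silyl ethers, alkenyl iodide and alkynylsilane are inert to DDQ.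

Step 27
Reactants: 43 primary alcohol
Product: 44 C10' carboxylic acid
Conditions: TEMPO (cat.), PhI(OAc)2, MeCN/pH 7 buffer, rt
Reagents that add atoms: water, O
Why: Oxoammonium oxidation of the primary alcohol through the aldehyde hydrate to the acid under near-neutral conditions.

Step 28
Reactants: 44 acid
Product: 45 chain methyl ester (C4'–C16'; (Z)-16'-iodide; 7',13',14'-OTES; 9',11'-OTBS; C4' alkynylsilane)
Conditions: TMSCHN2, MeOH/toluene, 0 °C
Reagents that add atoms: (trimethylsilyl)diazomethane, C[Si](C)(C)C=[N+]=[N-]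
Why: Diazoalkane esterification gives the C10' methyl ester without base, so C10' and the β-silyloxy groups are safe.

**Part C – union, ring B, ring C**

Step 29
Reactants: 13 cyclobutenone aldehyde; 45 chain alkenyl iodide
Product: 46 C17' allylic benzylic alcohol (mixture at C17' and at the cyclobutene carbinol)
Conditions: CrCl2 (8 equiv), NiCl2 (2 mol%), DMSO/THF, rt
Reagents that add atoms: none
Why: Nozaki–Hiyama–Kishi coupling: nickel-catalysed, CrCl2-mediated addition of the alkenyl iodide to the aldehyde with retention of the (Z) geometry, chemoselective for the aldehyde over ester and cyclobutenone.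

Step 30
Reactants: 46 alcohol
Product: 47 C17' aryl enone
Conditions: Dess–Martin periodinane, NaHCO3, CH2Cl2, rt
Reagents that add atoms: none
Why: Dess–Martin oxidation of the secondary alcohol removes the C17' stereocenter and gives the (Z)-enone.

Step 31
Reactants: 47 alkynylsilane
Product: 48 1-iodoalkyne (C4')
Conditions: N-iodosuccinimide, AgNO3 (cat.), acetone, rt, dark
Reagents that add atoms: N-iodosuccinimide, O=C1CCC(=O)N1I
Why: Silver-catalysed iododesilylation of the alkynylsilane, run without acid so that the ring A C–H is not iodinated.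

Step 32
Reactants: 48 iodoalkyne
Product: 49 (Z)-4'-iodo-4'-ene
Conditions: 2-nitrobenzenesulfonylhydrazide, Et3N, THF/i-PrOH, rt
Reagents that add atoms: none
Why: Diimide syn-hydrogenation of the iodoalkyne stops at the (Z)-iodoalkene; the tri- and tetrasubstituted alkenes should not be reduced.

Step 33
Reactants: 49 4-aryl-4-silyloxycyclobutenone
Product: 52 2-methoxy-3-methyl-1,4-naphthoquinone with the full C4'–C17' chain at C5, via dienylketene 50 (not isolated), via naphthol 51 (not isolated)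
Conditions: p-xylene (degassed), 130 °C; then PhI(OAc)2, MeCN/H2O, 0 °C
Reagents that add atoms: none
Why: Heating opens the cyclobutenone by a conrotatory 4π electrocyclic ring opening in which the silyloxy group rotates outward, so the aryl group of dienylketene 50 lies cis to the ketene. 6π electrocyclization of the ketene carbon onto C8a of ring A forms the C1–C8a bond and closes ring B as a six-membered carbocycle; a proton shift gives naphthol 51, which PhI(OAc)2 oxidizes to the quinone with loss of the silyl group. The closest known reaction type is the Moore rearrangement of squarate-derived 4-aryl-4-(silyloxy)cyclobutenones to 1,4-naphthoquinones. No stereocenter is created, and the carbinol stereocenter carried as a mixture disappears. The step needs site selectivity between the two ortho carbons of the aryl group and the right placement of OCH3 and CH3 on ring B: the first is secured because C5 already bears the C17' acyl group and only C8a carries hydrogen, the second by the order of the aryllithium and MeLi additions in steps 5 and 6.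

Step 34
Reactants: 52 2-methoxyquinone
Product: 53 2-amino-3-methylquinone
Conditions: NH3 (7 M in MeOH), THF, 0 °C → rt
Reagents that add atoms: ammonia, N
Why: Addition–elimination of ammonia at C2 of the vinylogous ester (aminolysis of a 2-methoxy-1,4-naphthoquinone); the hindered ester and enone should not react at this temperature.

Step 35
Reactants: 54 (E)-3-iodo-2-methylacrylic acid
Product: 55 (E)-2-methyl-3-(tributylstannyl)acrylic acid
Conditions: (Bu3Sn)2, PdCl2(PPh3)2 (cat.), i-Pr2NEt, N-methylpyrrolidone, 60 °C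
Reagents that add atoms: hexabutylditin, CCCC[Sn](CCCC)(CCCC)[Sn](CCCC)(CCCC)CCCC
Why: Palladium-catalysed stannylation of the alkenyl iodide with the distannane proceeds with retention of the (E) geometry.

Step 36
Reactants: 55 stannyl acid; 53 aminoquinone
Product: 57 N-[(E)-2-methyl-3-(tributylstannyl)acryloyl]aminoquinone, via acid chloride 56 (not isolated)
Conditions: 1-chloro-N,N,2-trimethylprop-1-en-1-amine, CH2Cl2, 0 °C; then 53, pyridine, DMAP (cat.), 0 → 40 °C
Reagents that add atoms: none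
Why: N-acylation of the 2-amino-1,4-naphthoquinone by the small, unhindered acid chloride 56, which is made under neutral conditions so the alkenylstannane is not protonolysed.

Step 37
Reactants: 57 iodide/stannane
Product: 58 protected macrocycle (ring C closed; 7',13',14'-OTES; 9',11'-OTBS; 6,8-OMOM)
Conditions: Pd2(dba)3, AsPh3, i-Pr2NEt, DMF/THF (1 mM), rt → 45 °C
Reagents that add atoms: none
Why: Intramolecular Stille coupling joins C3' and C4' with retention at both alkenes, closing the 23-membered ring C and giving the (2'E,4'Z)-dienamide directly.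

Step 38
Reactants: 58 protected macrocycle
Product: 59 CNP0244244.1
Conditions: HF (48% aq.), MeCN, 0 °C → rt; then 2 M HCl, MeOH, rt
Reagents that add atoms: none
Why: Acidic global deprotection: fluoride-assisted solvolysis of the five silyl ethers and acid methanolysis of the two aryl MOM ethers, which are activated by the ortho and peri carbonyl groups; no stereocenter is involved.

**Compound list**
1 | 2-methylresorcinol | Cc1c(O)cccc1O | starting material
2 | 1,3-bis(methoxymethoxy)-2-methylbenzene | Cc1c(OCOC)cccc1OCOC | intermediate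
3 | aryl pinacol boronate (5-boryl derivative of 2) | Cc1c(OCOC)cc(B2OC(C)(C)C(C)(C)O2)cc1OCOC | intermediate
4 | 5-iodo-1,3-bis(methoxymethoxy)-2-methylbenzene | Cc1c(OCOC)cc(I)cc1OCOC | intermediate
5 | [6-iodo-2,4-bis(methoxymethoxy)-3-methylphenyl]lithium | Cc1c(OCOC)cc(I)c([Li])c1OCOC | intermediate
6 | 6-iodo-2,4-bis(methoxymethoxy)-3-methylbenzaldehyde | Cc1c(OCOC)cc(I)c(C=O)c1OCOC | intermediate
7 | 1-(dimethoxymethyl)-6-iodo-2,4-bis(methoxymethoxy)-3-methylbenzene | Cc1c(OCOC)cc(I)c(C(OC)OC)c1OCOC | intermediate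
8 | dimethyl squarate | COC1=C(OC)C(=O)C1=O | starting material
9 | [2-(dimethoxymethyl)-3,5-bis(methoxymethoxy)-4-methylphenyl]lithium | Cc1c(OCOC)cc([Li])c(C(OC)OC)c1OCOC | intermediate
10 | lithium 1-aryl-2,3-dimethoxy-4-oxocyclobut-2-en-1-olate | Cc1c(OCOC)cc(C2(O[Li])C(OC)=C(OC)C2=O)c(C(OC)OC)c1OCOC | intermediate
11 | 4-aryl-2,3-dimethoxy-4-(triethylsilyloxy)cyclobut-2-en-1-one | Cc1c(OCOC)cc(C2(O[Si](CC)(CC)CC)C(OC)=C(OC)C2=O)c(C(OC)OC)c1OCOC | intermediate
12 | lithium 1-methylcyclobutenolate (MeLi adduct of 11) | Cc1c(OCOC)cc(C2(O[Si](CC)(CC)CC)C(OC)=C(OC)C2(C)O[Li])c(C(OC)OC)c1OCOC | intermediate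
13 | 4-[2-formyl-3,5-bis(methoxymethoxy)-4-methylphenyl]-2-methoxy-3-methyl-4-(triethylsilyloxy)cyclobut-2-en-1-one | Cc1c(OCOC)cc(C2(O[Si](CC)(CC)CC)C(C)=C(OC)C2=O)c(C=O)c1OCOC | intermediate
14 | (R)-4-benzyl-3-propionyloxazolidin-2-one | CCC(=O)N1[C@H](Cc2ccccc2)COC1=O | starting material
15 | methacrolein | CC(=C)C=O | starting material
16 | (Z)-dibutylboron enolate of 14 | C/C=C(\OB(CCCC)CCCC)N1[C@H](Cc2ccccc2)COC1=O | intermediate
17 | (R)-4-benzyl-3-[(2R,3R)-3-hydroxy-2,4-dimethylpent-4-enoyl]oxazolidin-2-one | C=C(C)[C@H](O)[C@@H](C)C(=O)N1[C@H](Cc2ccccc2)COC1=O | intermediate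
18 | (R)-4-benzyl-3-[(2R,3R)-3-hydroxy-2-methyl-4-oxopentanoyl]oxazolidin-2-one | CC(=O)[C@H](O)[C@@H](C)C(=O)N1[C@H](Cc2ccccc2)COC1=O | intermediate
19 | (R)-4-benzyl-3-[(2R,3R,4R)-3,4-dihydroxy-2,4-dimethylhept-5-ynoyl]oxazolidin-2-one | CC#C[C@@](C)(O)[C@H](O)[C@@H](C)C(=O)N1[C@H](Cc2ccccc2)COC1=O | intermediate
20 | acetonide of 19 | CC#C[C@@]1(C)OC(C)(C)O[C@@H]1[C@@H](C)C(=O)N1[C@H](Cc2ccccc2)COC1=O | intermediate
21 | (S)-2-[(4R,5R)-2,2,5-trimethyl-5-(prop-1-ynyl)-1,3-dioxolan-4-yl]propan-1-ol | CC#C[C@@]1(C)OC(C)(C)O[C@@H]1[C@@H](C)CO | intermediate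
22 | C11' aldehyde (aldehyde of 21) | CC#C[C@@]1(C)OC(C)(C)O[C@@H]1[C@@H](C)C=O | intermediate
23 | 3-[(4-methoxybenzyl)oxy]propanoic acid | COc1ccc(COCCC(=O)O)cc1 | starting material
24 | (S)-4-benzyloxazolidin-2-one | O=C1N[C@@H](Cc2ccccc2)CO1 | starting material
25 | mixed pivalic anhydride of 23 | COc1ccc(COCCC(=O)OC(=O)C(C)(C)C)cc1 | intermediate
26 | (S)-4-benzyl-3-{3-[(4-methoxybenzyl)oxy]propanoyl}oxazolidin-2-one | COc1ccc(COCCC(=O)N2[C@@H](Cc3ccccc3)COC2=O)cc1 | intermediate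
27 | (Z)-dibutylboron enolate of 26 | COc1ccc(COC/C=C(\OB(CCCC)CCCC)N2[C@@H](Cc3ccccc3)COC2=O)cc1 | intermediate
28 | syn aldol adduct (C9' imide, C10' CH2OPMB, C11' OH, 13',14'-acetonide) | CC#C[C@@]1(C)OC(C)(C)O[C@@H]1[C@@H](C)[C@@H](O)[C@H](COCc2ccc(OC)cc2)C(=O)N2[C@@H](Cc3ccccc3)COC2=O | intermediate
29 | C11' TBS ether of 28 | CC#C[C@@]1(C)OC(C)(C)O[C@@H]1[C@@H](C)[C@@H](O[Si](C)(C)C(C)(C)C)[C@H](COCc2ccc(OC)cc2)C(=O)N2[C@@H](Cc3ccccc3)COC2=O | intermediate
30 | C9' primary alcohol | CC#C[C@@]1(C)OC(C)(C)O[C@@H]1[C@@H](C)[C@@H](O[Si](C)(C)C(C)(C)C)[C@H](COCc2ccc(OC)cc2)CO | intermediate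
31 | C9' aldehyde | CC#C[C@@]1(C)OC(C)(C)O[C@@H]1[C@@H](C)[C@@H](O[Si](C)(C)C(C)(C)C)[C@H](COCc2ccc(OC)cc2)C=O | intermediate
32 | crotylation product (C9' OH, C8' CH3, vinyl) | CC#C[C@@]1(C)OC(C)(C)O[C@@H]1[C@@H](C)[C@@H](O[Si](C)(C)C(C)(C)C)[C@H](COCc2ccc(OC)cc2)[C@H](O)[C@H](C)C=C | intermediate
33 | 9',11'-bis-TBS ether alkene | CC#C[C@@]1(C)OC(C)(C)O[C@@H]1[C@@H](C)[C@@H](O[Si](C)(C)C(C)(C)C)[C@H](COCc2ccc(OC)cc2)[C@H](O[Si](C)(C)C(C)(C)C)[C@H](C)C=C | intermediate
34 | C7' aldehyde | CC#C[C@@]1(C)OC(C)(C)O[C@@H]1[C@@H](C)[C@@H](O[Si](C)(C)C(C)(C)C)[C@H](COCc2ccc(OC)cc2)[C@H](O[Si](C)(C)C(C)(C)C)[C@H](C)C=O | intermediate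
35 | (S)-4-(trimethylsilyl)but-3-yn-2-ol | C[C@H](O)C#C[Si](C)(C)C | starting material
36 | (S)-4-(trimethylsilyl)but-3-yn-2-yl methanesulfonate | C[C@H](OS(C)(=O)=O)C#C[Si](C)(C)C | intermediate
37 | ethyl[(M)-1-(trimethylsilyl)buta-1,2-dienyl]zinc | CC[Zn]C([Si](C)(C)C)=[C@@]=C(C)[H] | intermediate
38 | homopropargylic alcohol (C7' OH, C6' CH3, alkynylsilane, acetonide) | CC#C[C@@]1(C)OC(C)(C)O[C@@H]1[C@@H](C)[C@@H](O[Si](C)(C)C(C)(C)C)[C@H](COCc2ccc(OC)cc2)[C@H](O[Si](C)(C)C(C)(C)C)[C@H](C)[C@H](O)[C@H](C)C#C[Si](C)(C)C | intermediate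
39 | 7',13',14'-triol | CC#C[C@@](C)(O)[C@H](O)[C@@H](C)[C@@H](O[Si](C)(C)C(C)(C)C)[C@H](COCc1ccc(OC)cc1)[C@H](O[Si](C)(C)C(C)(C)C)[C@H](C)[C@H](O)[C@H](C)C#C[Si](C)(C)C | intermediate
40 | sodium 1,2-oxaluminol-3-ene ate complex (O14'–Al–C16'; other hydroxyls drawn free) | [Na+].CC1=C[C@](C)([C@H](O)[C@@H](C)[C@@H](O[Si](C)(C)C(C)(C)C)[C@H](COCc2ccc(OC)cc2)[C@H](O[Si](C)(C)C(C)(C)C)[C@H](C)[C@H](O)[C@H](C)C#C[Si](C)(C)C)O[Al-]1(OCCOC)OCCOC | intermediate
41 | (Z)-16'-iodo triol | C/C(I)=C/[C@@](C)(O)[C@H](O)[C@@H](C)[C@@H](O[Si](C)(C)C(C)(C)C)[C@H](COCc1ccc(OC)cc1)[C@H](O[Si](C)(C)C(C)(C)C)[C@H](C)[C@H](O)[C@H](C)C#C[Si](C)(C)C | intermediate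
42 | tris-TES ether PMB ether | C/C(I)=C/[C@@](C)(O[Si](CC)(CC)CC)[C@H](O[Si](CC)(CC)CC)[C@@H](C)[C@@H](O[Si](C)(C)C(C)(C)C)[C@H](COCc1ccc(OC)cc1)[C@H](O[Si](C)(C)C(C)(C)C)[C@H](C)[C@H](O[Si](CC)(CC)CC)[C@H](C)C#C[Si](C)(C)C | intermediate
43 | primary alcohol at the C10' branch | C/C(I)=C/[C@@](C)(O[Si](CC)(CC)CC)[C@H](O[Si](CC)(CC)CC)[C@@H](C)[C@@H](O[Si](C)(C)C(C)(C)C)[C@H](CO)[C@H](O[Si](C)(C)C(C)(C)C)[C@H](C)[C@H](O[Si](CC)(CC)CC)[C@H](C)C#C[Si](C)(C)C | intermediate
44 | C10' carboxylic acid | C/C(I)=C/[C@@](C)(O[Si](CC)(CC)CC)[C@H](O[Si](CC)(CC)CC)[C@@H](C)[C@@H](O[Si](C)(C)C(C)(C)C)[C@H](C(=O)O)[C@H](O[Si](C)(C)C(C)(C)C)[C@H](C)[C@H](O[Si](CC)(CC)CC)[C@H](C)C#C[Si](C)(C)C | intermediate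
45 | chain methyl ester ((Z)-16'-iodide, C4' alkynylsilane) | C/C(I)=C/[C@@](C)(O[Si](CC)(CC)CC)[C@H](O[Si](CC)(CC)CC)[C@@H](C)[C@@H](O[Si](C)(C)C(C)(C)C)[C@H](C(=O)OC)[C@H](O[Si](C)(C)C(C)(C)C)[C@H](C)[C@H](O[Si](CC)(CC)CC)[C@H](C)C#C[Si](C)(C)C | intermediate
46 | C17' alcohol (coupling product of 13 and 45) | OC(c1c(C2(O[Si](CC)(CC)CC)C(C)=C(OC)C2=O)cc(OCOC)c(C)c1OCOC)/C(C)=C\[C@@](C)(O[Si](CC)(CC)CC)[C@H](O[Si](CC)(CC)CC)[C@@H](C)[C@@H](O[Si](C)(C)C(C)(C)C)[C@H](C(=O)OC)[C@H](O[Si](C)(C)C(C)(C)C)[C@H](C)[C@H](O[Si](CC)(CC)CC)[C@H](C)C#C[Si](C)(C)C | intermediate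
47 | C17' aryl (Z)-enone, alkynylsilane | O=C(c1c(C2(O[Si](CC)(CC)CC)C(C)=C(OC)C2=O)cc(OCOC)c(C)c1OCOC)/C(C)=C\[C@@](C)(O[Si](CC)(CC)CC)[C@H](O[Si](CC)(CC)CC)[C@@H](C)[C@@H](O[Si](C)(C)C(C)(C)C)[C@H](C(=O)OC)[C@H](O[Si](C)(C)C(C)(C)C)[C@H](C)[C@H](O[Si](CC)(CC)CC)[C@H](C)C#C[Si](C)(C)C | intermediate
48 | 1-iodoalkyne | O=C(c1c(C2(O[Si](CC)(CC)CC)C(C)=C(OC)C2=O)cc(OCOC)c(C)c1OCOC)/C(C)=C\[C@@](C)(O[Si](CC)(CC)CC)[C@H](O[Si](CC)(CC)CC)[C@@H](C)[C@@H](O[Si](C)(C)C(C)(C)C)[C@H](C(=O)OC)[C@H](O[Si](C)(C)C(C)(C)C)[C@H](C)[C@H](O[Si](CC)(CC)CC)[C@H](C)C#CI | intermediate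
49 | (Z)-4'-iodoalkene cyclobutenone | O=C(c1c(C2(O[Si](CC)(CC)CC)C(C)=C(OC)C2=O)cc(OCOC)c(C)c1OCOC)/C(C)=C\[C@@](C)(O[Si](CC)(CC)CC)[C@H](O[Si](CC)(CC)CC)[C@@H](C)[C@@H](O[Si](C)(C)C(C)(C)C)[C@H](C(=O)OC)[C@H](O[Si](C)(C)C(C)(C)C)[C@H](C)[C@H](O[Si](CC)(CC)CC)[C@H](C)/C=C\I | intermediate
50 | aryl dienylketene | O=C=C(OC)/C(C)=C(/O[Si](CC)(CC)CC)c1cc(OCOC)c(C)c(OCOC)c1C(=O)/C(C)=C\[C@@](C)(O[Si](CC)(CC)CC)[C@H](O[Si](CC)(CC)CC)[C@@H](C)[C@@H](O[Si](C)(C)C(C)(C)C)[C@H](C(=O)OC)[C@H](O[Si](C)(C)C(C)(C)C)[C@H](C)[C@H](O[Si](CC)(CC)CC)[C@H](C)/C=C\I | intermediate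
51 | 2-methoxy-3-methyl-4-(triethylsilyloxy)naphthalen-1-ol with ring A substituents and chain | COc1c(C)c(O[Si](CC)(CC)CC)c2c(C(=O)/C(C)=C\[C@@](C)(O[Si](CC)(CC)CC)[C@H](O[Si](CC)(CC)CC)[C@@H](C)[C@@H](O[Si](C)(C)C(C)(C)C)[C@H](C(=O)OC)[C@H](O[Si](C)(C)C(C)(C)C)[C@H](C)[C@H](O[Si](CC)(CC)CC)[C@H](C)/C=C\I)c(OCOC)c(C)c(OCOC)c2c1O | intermediate
52 | 2-methoxy-3,7-dimethyl-6,8-bis(methoxymethoxy)-1,4-naphthoquinone with the C4'–C17' acyl chain at C5 | COC1=C(C)C(=O)c2c(C(=O)/C(C)=C\[C@@](C)(O[Si](CC)(CC)CC)[C@H](O[Si](CC)(CC)CC)[C@@H](C)[C@@H](O[Si](C)(C)C(C)(C)C)[C@H](C(=O)OC)[C@H](O[Si](C)(C)C(C)(C)C)[C@H](C)[C@H](O[Si](CC)(CC)CC)[C@H](C)/C=C\I)c(OCOC)c(C)c(OCOC)c2C1=O | intermediate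
53 | 2-amino analogue of 52 | NC1=C(C)C(=O)c2c(C(=O)/C(C)=C\[C@@](C)(O[Si](CC)(CC)CC)[C@H](O[Si](CC)(CC)CC)[C@@H](C)[C@@H](O[Si](C)(C)C(C)(C)C)[C@H](C(=O)OC)[C@H](O[Si](C)(C)C(C)(C)C)[C@H](C)[C@H](O[Si](CC)(CC)CC)[C@H](C)/C=C\I)c(OCOC)c(C)c(OCOC)c2C1=O | intermediate
54 | (E)-3-iodo-2-methylacrylic acid | OC(=O)/C(C)=C/I | starting material
55 | (E)-2-methyl-3-(tributylstannyl)acrylic acid | OC(=O)/C(C)=C/[Sn](CCCC)(CCCC)CCCC | intermediate
56 | (E)-2-methyl-3-(tributylstannyl)acryloyl chloride | ClC(=O)/C(C)=C/[Sn](CCCC)(CCCC)CCCC | intermediate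
57 | stannylacrylamide of 53 | CCCC[Sn](CCCC)(CCCC)/C=C(\C)C(=O)NC1=C(C)C(=O)c2c(C(=O)/C(C)=C\[C@@](C)(O[Si](CC)(CC)CC)[C@H](O[Si](CC)(CC)CC)[C@@H](C)[C@@H](O[Si](C)(C)C(C)(C)C)[C@H](C(=O)OC)[C@H](O[Si](C)(C)C(C)(C)C)[C@H](C)[C@H](O[Si](CC)(CC)CC)[C@H](C)/C=C\I)c(OCOC)c(C)c(OCOC)c2C1=O | intermediate
58 | protected macrocycle | COC(=O)[C@@H]1[C@H](O[Si](C)(C)C(C)(C)C)[C@H](C)[C@H](O[Si](CC)(CC)CC)[C@H](C)/C=C\C=C(/C)C(=O)NC2=C(C)C(=O)c3c(c(OCOC)c(C)c(OCOC)c3C(=O)/C(C)=C\[C@@](C)(O[Si](CC)(CC)CC)[C@H](O[Si](CC)(CC)CC)[C@@H](C)[C@H]1O[Si](C)(C)C(C)(C)C)C2=O | intermediate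
59 | CNP0244244.1 (6'R,7'R,8'R,9'R,10'R,11'R,12'S,13'R,14'R; 2'E,4'Z,15'Z) | COC(=O)[C@@H]1[C@H](O)[C@H](C)[C@H](O)[C@H](C)/C=C\C=C(/C)C(=O)NC2=C(C)C(=O)c3c(c(O)c(C)c(O)c3C(=O)/C(C)=C\[C@@](C)(O)[C@H](O)[C@@H](C)[C@H]1O)C2=O | target

**Totals and risks**
Total step count: 38. Longest linear sequence: 29 steps (from 14 through steps 7–12, 14–20, 22–34 and 36–38).

Steps most likely to fail:

1. Step 29. Both partners are hindered (an aldehyde between two ortho substituents, an alkenyl iodide next to a fully substituted carbon), so addition may be slow and protodeiodination of 45 or reductive dimerization of the aldehyde may take over. Fallback, from 45 and 13, returning at 47: 45 is stannylated (Me3SnSnMe3, Pd(PPh3)4, toluene, 80 °C) to the (Z)-alkenyl(trimethyl)stannane F1. Aldehyde 13 is oxidized (NaClO2, NaH2PO4, 2-methylbut-2-ene) to the benzoic acid F2, which 1-chloro-N,N,2-trimethylprop-1-en-1-amine converts into the aroyl chloride F3. A palladium-catalysed acyl Stille coupling of F3 with F1 (Pd2(dba)3, tri(2-furyl)phosphine, CuI) should give enone 47 directly, without the alcohol 46.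

2. Step 36. The nitrogen of the aminoquinone is a weak, vinylogous-amide nucleophile, so acylation may stall while the acid chloride decomposes or the stannane is protonolysed. Fallback, from 53, returning at 57: 53 is reduced with aqueous Na2S2O4 in EtOAc to the air-sensitive 2-aminonaphthalene-1,4-diol F4, whose aniline-type nitrogen is acylated by 56 (pyridine, CH2Cl2, −20 °C) to the amido hydroquinone F5; exposure to air (or Ag2O) should reoxidize F5 to quinone 57.

3. Step 9. The magnesium aldolate of the β-hydroxy imide may fragment by retro-aldol reaction, or the Grignard reagent may attack the imide, before addition to the ketone; facial control would then also erode. Fallback, from 17, returning at 19: 17 is converted with 4-methoxybenzyl trichloroacetimidate and catalytic TfOH into the PMB ether F6. Lemieux–Johnson cleavage gives the α-alkoxy ketone F7, and chelate-controlled addition of CH3C≡CMgBr (one equivalent suffices, no alkoxide is formed) gives the tertiary alcohol F8. DDQ in wet CH2Cl2 removes the PMB group to give diol 19.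

**Further compounds**
F1 | step 29 | (Z)-16'-(trimethylstannyl) analogue of 45 | C/C([Sn](C)(C)C)=C/[C@@](C)(O[Si](CC)(CC)CC)[C@H](O[Si](CC)(CC)CC)[C@@H](C)[C@@H](O[Si](C)(C)C(C)(C)C)[C@H](C(=O)OC)[C@H](O[Si](C)(C)C(C)(C)C)[C@H](C)[C@H](O[Si](CC)(CC)CC)[C@H](C)C#C[Si](C)(C)C
F2 | step 29 | benzoic acid from 13 | Cc1c(OCOC)cc(C2(O[Si](CC)(CC)CC)C(C)=C(OC)C2=O)c(C(=O)O)c1OCOC
F3 | step 29 | aroyl chloride from F2 | Cc1c(OCOC)cc(C2(O[Si](CC)(CC)CC)C(C)=C(OC)C2=O)c(C(=O)Cl)c1OCOC
F4 | step 36 | 2-aminonaphthalene-1,4-diol from 53 | Nc1c(C)c(O)c2c(C(=O)/C(C)=C\[C@@](C)(O[Si](CC)(CC)CC)[C@H](O[Si](CC)(CC)CC)[C@@H](C)[C@@H](O[Si](C)(C)C(C)(C)C)[C@H](C(=O)OC)[C@H](O[Si](C)(C)C(C)(C)C)[C@H](C)[C@H](O[Si](CC)(CC)CC)[C@H](C)/C=C\I)c(OCOC)c(C)c(OCOC)c2c1O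
F5 | step 36 | amido hydroquinone (reduced form of 57) | CCCC[Sn](CCCC)(CCCC)/C=C(\C)C(=O)Nc1c(C)c(O)c2c(C(=O)/C(C)=C\[C@@](C)(O[Si](CC)(CC)CC)[C@H](O[Si](CC)(CC)CC)[C@@H](C)[C@@H](O[Si](C)(C)C(C)(C)C)[C@H](C(=O)OC)[C@H](O[Si](C)(C)C(C)(C)C)[C@H](C)[C@H](O[Si](CC)(CC)CC)[C@H](C)/C=C\I)c(OCOC)c(C)c(OCOC)c2c1O
F6 | step 9 | PMB ether of 17 | C=C(C)[C@H](OCc1ccc(OC)cc1)[C@@H](C)C(=O)N1[C@H](Cc2ccccc2)COC1=O
F7 | step 9 | α-(PMB-oxy) methyl ketone | CC(=O)[C@H](OCc1ccc(OC)cc1)[C@@H](C)C(=O)N1[C@H](Cc2ccccc2)COC1=O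
F8 | step 9 | propynyl adduct of F7 | CC#C[C@@](C)(O)[C@H](OCc1ccc(OC)cc1)[C@@H](C)C(=O)N1[C@H](Cc2ccccc2)COC1=O
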